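Time at temperature is what a left-handed excess has to outlast in these flasks, so I ask how long it lasts.

the same everywhere: left-handed substrate 0.20 M; right-handed substrate 0.20 M; free catalyst 0.20 mM
- alder: coupling partner 0.20 M; protic impurity 0.015 M; temperature 110 °C; run made earlier
- green: coupling partner 0.200 M; protic impurity 0.0100 M; temperature 110 °C; time 5.0 min
- violet: coupling partner 0.200 M; protic impurity 0.0100 M; at 85 °C until 2.5 min, from then on at 110 °C; time 5.0 min
- teal: coupling partner 0.200 M; protic impurity 0.0100 M; temperature 85 °C; time 5.0 min

- alder (time / s: left-handed product / %, right-handed product / %): 20.0: 9.0, 2.3; 40.0: 13.2, 5.8; 50.0: 14.3, 7.3; 80.0: 17.1, 11.3; 90.0: 17.5, 12.6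

(standard deviation of a reading: 0.5 percentage points)

- free catalyst is single-handed; left-handed substrate and right-handed substrate are mirror images of each other, charged as a racemate, each of them at the stated concentration
- what was read earlier has a scatter of 0.5 percentage points, one standard deviation
- an excess is the difference of the two amounts in percent of their sum
- the earlier runs do not show what temperature does; that part of a forecast is a guess
- an excess is below zero if the other one leads
- no earlier run changes the charge of protic impurity; that part of a forecast is a guess

- the best flask by excess of left-handed product over right-handed product; "all alike" if 1.5 percentage points covers them all (green / violet / teal / all alike)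
- excess of left-handed product over right-handed product at the end, green
- excess of left-handed product over right-handed product at the end, violet
- excess of left-handed product over right-handed product at the end, teal

I follow one molecule of left-handed product in the alder run and suppose that at each moment it either stays or flips to right-handed product, so that the gap c(left-handed product) − c(right-handed product) is fed by new product and drained in proportion to itself. The reading at 20.0 s gives a feed excess of about 59.3%. From 50.0 s to 90.0 s total product grows by 8.5 percentage points, yet the gap falls from 7 points to 4.9 points, so, if the feed keeps that excess, the drain took the fed share of that growth plus the fall. Over the mean gap and 40.0 s this reads as a constant of 0.0300 /s, a rough reading that carries the scatter of 0.5 points. That gives 23.1 s, the memory half-life, the time in which the drain halves the gap without feed.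

Green's 5.0 min is 13.0 memory half-lives, so its excess is a balance of feed against drain, on the way from kinetic to thermodynamic control. In the alder readings the late feed lies below the mean feed, so I expect green positive but under 6.59%. Violet's hot stretch is 6.49 memory half-lives, and by the same rule I expect violet under 13.2%. For teal I have no temperature law, so I pick it as the best flask on a guess.

The forecast reads the run as “a left-selective catalyst turning into a right-selective form” and gives −10% for green, 1% for violet and 30% for teal, with teal best.

The flasks give 1.02% for green, 2.69% for violet and 51.4% for teal, so teal leads, with green under my estimate of 6.59% and violet under my estimate of 13.2%.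

    left-handed product ⇌ right-handed product (k = 0.0150 /s, Ea = 111 kJ/mol)
    free catalyst + left-handed substrate ⇌ catalyst intermediate A (K = 6.40 /M, k = 16000 /M/s, Ea = 37.0 kJ/mol, ΔH = −65.0 kJ/mol)
    free catalyst + right-handed substrate ⇌ catalyst intermediate B (K = 2.50 /M, k = 2600 /M/s, Ea = 40.0 kJ/mol, ΔH = −12.0 kJ/mol)
    coupling partner + catalyst intermediate A → free catalyst + left-handed product (k = 140 /M/s, Ea = 59.0 kJ/mol)
    coupling partner + catalyst intermediate B → free catalyst + right-handed product (k = 43.0 /M/s, Ea = 48.0 kJ/mol)
    coupling partner + protic impurity → quenched reagent (k = 9.80 /M/s, Ea = 61.0 kJ/mol)
    (constants at 110 °C)

The flip of left-handed product into right-handed product is the largest single effect between the flasks: with what temperature does to this step taken away, green trails teal by 15 points instead of 50 points. In teal the relaxation half-life of the two products by this step alone is 4.38 min, ten times the 23.1 s I read at 110 °C. Counting on from the teal gap of 19 points, the further 15.0 min of the teal flask read at 20 min are 3.42 of these half-lives, in which the drain without feed leaves a gap of 1.8 points; while coupling partner falls from 20.0% to 0.791% of its charge, that flask stands at a gap of 3 points, an excess of 6.35%.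

All runs are calculated for an exercise; scatter was added.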